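**Retrosynthetic overview**

1. Chain lettering: ring A–C-a(Me)–C-b(OCOEt)–C-c(Me)–C-d(OAc)–C-e(Me)=C-f–C-g(Me)–ring B–C-h(Me)–C-i(OH)–Et. Last bond C-f–C-g: Ni-catalysed enantioconvergent reductive coupling of ring B chloride 9 with alkenyl iodide 18, the silyl ether being cleaved in the quench.
2. 18 ⇐ propionylation of 17 ⇐ C-a–C-b: Felkin-controlled BF3 vinylogous Mukaiyama aldol of pyrone silyl dienol ether 5 with β-acetoxy aldehyde 16.
3. 16 ⇐ acetylation and terminal-alkene cleavage of 13 ⇐ C-c–C-d: chiral phosphoric acid-catalysed anti-crotylboration of achiral iodoenal 11.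
4. 9 ⇐ lateral chlorination of 7 ⇐ C-h–C-i: new IDPi-catalysed enantioselective vinylogous Mukaiyama aldol of 5 with propanal.
5. Rings: the γ-pyrone ring is made once (step 1) and its dienol ether 5 is used twice, first as ring B (step 3), then as ring A (step 9); no ring is closed afterwards.

Assumption: (E)-3-iodo-2-methylprop-2-en-1-ol (10), (E)-crotylboronic acid pinacol ester (12) and the chiral catalysts and ligand are bought; every carbon building block is achiral.

**Route**

Step 1
Reactants: 1 3-pentanone; 2 propionic acid (2.2 equiv)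
Product: 3 2,6-diethyl-3,5-dimethyl-4H-pyran-4-one
Conditions: polyphosphoric acid, 95 °C, 6 h; ice, extraction, distillation
Reagents that add atoms: none
Why: Polyphosphoric acid brings about double C-acylation of the ketone by propionic acid and cyclodehydration of the 1,3,5-triketone (classical one-pot γ-pyrone synthesis); the product is achiral and symmetric.

Step 2
Reactants: 3 2,6-diethyl-3,5-dimethyl-4H-pyran-4-one
Product: 5 triethyl{[(2Z)-6-ethyl-2-ethylidene-3,5-dimethyl-2H-pyran-4-yl]oxy}silane, via lithium dienolate 4 (not isolated)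
Conditions: LiN(SiMe3)2 (1.05 equiv), THF, −78 °C, 30 min; Et3SiCl, −78 → 0 °C; pentane, filtration under argon, used crude
Reagents that add atoms: chlorotriethylsilane, CC[Si](Cl)(CC)CC
Why: The 2-ethyl group is a vinylogous α-position, so the amide base gives the lateral dienolate, which is O-silylated by the hard silyl chloride (enolate O-silylation); allylic strain with the ring methyl turns the ethylidene methyl toward the ring oxygen (Z).

Step 3
Reactants: 5 triethyl{[(2Z)-6-ethyl-2-ethylidene-3,5-dimethyl-2H-pyran-4-yl]oxy}silane; 6 propanal (1.5 equiv)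
Product: 7 2-ethyl-3,5-dimethyl-6-[(2S,3S)-3-(triethylsilyloxy)pentan-2-yl]-4H-pyran-4-one
Conditions: (S,S)-IDPi (imidodiphosphorimidate Brønsted acid from 3,3'-diaryl-BINOL with N-triflyl groups, 3 mol%), toluene, −78 °C, 24 h; Et3N quench
Reagents that add atoms: none
Why: Proposed new method: catalytic enantioselective vinylogous Mukaiyama aldol of a pyrone "anhydrobase". The IDPi acid is silylated by 5 to a chiral silylium/IDPi ion pair that silylates propanal; the exocyclic ethylidene carbon of 5 (the only unhindered nucleophilic terminus, whose attack re-aromatises the ring to a 4-silyloxypyrylium) adds to the Re face of the confined silyloxocarbenium through an open synclinal transition state with the aldehyde ethyl group anti to the pyran ring (hence anti, 2S,3S); the silyloxypyrylium then passes its silyl group to the next aldehyde and releases 7. The closest known reaction types are IDPi- and disulfonimide-catalysed (vinylogous) Mukaiyama aldol additions of enol silanes and silyl dienolates, and the stoichiometric, racemic lithium-dienolate aldol of 2-ethyl-4-pyrones.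

Step 4
Reactants: 7 2-ethyl-3,5-dimethyl-6-[(2S,3S)-3-(triethylsilyloxy)pentan-2-yl]-4H-pyran-4-one
Product: 9 2-(1-chloroethyl)-3,5-dimethyl-6-[(2S,3S)-3-(triethylsilyloxy)pentan-2-yl]-4H-pyran-4-one (both CHCl epimers), via lithium dienolate 8 (not isolated)
Conditions: LiN(SiMe3)2 (1.05 equiv), THF, −78 °C; cannulated into C2Cl6 (1.5 equiv), THF, −78 °C
Reagents that add atoms: hexachloroethane, ClC(Cl)(Cl)C(Cl)(Cl)Cl
Why: Kinetic deprotonation takes the unhindered ethyl CH2 and not the branched methine, and the dienolate is chlorinated at the lateral carbon with re-aromatisation (electrophilic enolate halogenation); the CHCl centre forms unselectively, which does not matter because step 11 is stereoconvergent.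

Step 5
Reactants: 10 (E)-3-iodo-2-methylprop-2-en-1-ol
Product: 11 (E)-3-iodo-2-methylprop-2-enal
Conditions: MnO2 (15 equiv), CH2Cl2, rt, 2 h; filtered, used directly
Reagents that add atoms: none
Why: MnO2 oxidises the allylic alcohol to the enal (allylic oxidation) without touching the alkenyl iodide or the E geometry.

Step 6
Reactants: 11 (E)-3-iodo-2-methylprop-2-enal; 12 (E)-crotylboronic acid pinacol ester (1.2 equiv)
Product: 13 (1E,3R,4R)-1-iodo-2,4-dimethylhexa-1,5-dien-3-ol
Conditions: (R)-TRIP phosphoric acid (5 mol%), toluene, −30 °C, 24 h; aqueous work-up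
Reagents that add atoms: none
Why: Chiral phosphoric acid-catalysed crotylboration through a closed chair transition state turns the E-crotyl geometry into the anti relationship, while the acid (hydrogen-bonded to a boronate oxygen and the formyl H) directs attack to the aldehyde Re face as it does for aryl and alkenyl aldehydes, setting (R) at C-d and (R) at C-c by metal-free asymmetric catalysis.

Step 7
Reactants: 13 (1E,3R,4R)-1-iodo-2,4-dimethylhexa-1,5-dien-3-ol
Product: 14 (1E,3R,4R)-1-iodo-2,4-dimethylhexa-1,5-dien-3-yl acetate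
Conditions: Ac2O, pyridine, DMAP (5 mol%), CH2Cl2, 0 °C → rt
Reagents that add atoms: acetic anhydride, CC(=O)OC(C)=O
Why: DMAP-catalysed acetylation of the secondary allylic alcohol; no stereocentre is touched and the acetate of the target is in place.

Step 8
Reactants: 14 (1E,3R,4R)-1-iodo-2,4-dimethylhexa-1,5-dien-3-yl acetate
Product: 16 (2S,3R,4E)-3-acetoxy-5-iodo-2,4-dimethylpent-4-enal, via diol 15 (not isolated)
Conditions: OsO4 (2 mol%), NaIO4 (4 equiv), 2,6-lutidine (2 equiv), dioxane/H2O 3:1, rt; used crude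
Reagents that add atoms: osmium tetroxide OsO4, O=[Os](=O)(=O)=O; sodium periodate NaIO4, [Na+].[O-]I(=O)(=O)=O; water, O
Why: Lemieux–Johnson cleavage: OsO4 dihydroxylates the monosubstituted terminal alkene in preference to the hindered, electron-poor alkenyl iodide and NaIO4 cleaves the diol; the lutidine buffer protects the α-stereocentre and the β-acetoxy group.

Step 9
Reactants: 16 (2S,3R,4E)-3-acetoxy-5-iodo-2,4-dimethylpent-4-enal; 5 triethyl{[(2Z)-6-ethyl-2-ethylidene-3,5-dimethyl-2H-pyran-4-yl]oxy}silane (1.3 equiv)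
Product: 17 (1E,3R,4R,5R,6R)-6-(6-ethyl-3,5-dimethyl-4-oxo-4H-pyran-2-yl)-5-hydroxy-1-iodo-2,4-dimethylhept-1-en-3-yl acetate
Conditions: BF3·OEt2 (1.5 equiv), CH2Cl2, −78 °C, 2 h; aq. NaHCO3
Reagents that add atoms: none
Why: Proposed new method: second use of the pyrone dienol ether as a Mukaiyama donor (as unprecedented as in step 3), here with stoichiometric BF3 and substrate control. BF3 activates the aldehyde and the ethylidene carbon of 5 attacks its Si face with re-aromatisation; Felkin–Anh control by the α-methyl group and 1,3-anti induction by the β-acetoxy group reinforce each other in this anti aldehyde and give (R) at C-b, and the open synclinal transition state of step 3 (aldehyde chain anti to the pyran ring) gives the anti C-a/C-b relationship, i.e. (R) at C-a. The closest known reaction type is the BF3-mediated (vinylogous) Mukaiyama aldol addition of silyl dienol ethers to α-methyl-β-oxygenated aldehydes.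

Step 10
Reactants: 17 (1E,3R,4R,5R,6R)-6-(6-ethyl-3,5-dimethyl-4-oxo-4H-pyran-2-yl)-5-hydroxy-1-iodo-2,4-dimethylhept-1-en-3-yl acetate
Product: 18 (1E,3R,4R,5R,6R)-3-acetoxy-6-(6-ethyl-3,5-dimethyl-4-oxo-4H-pyran-2-yl)-1-iodo-2,4-dimethylhept-1-en-5-yl propanoate
Conditions: (EtCO)2O (5 equiv), DMAP (0.3 equiv), pyridine, CH2Cl2, 0 °C → rt
Reagents that add atoms: propionic anhydride, CCC(=O)OC(=O)CC
Why: DMAP-catalysed acylation of the secondary alcohol; excess anhydride makes esterification faster than 1,3-acetyl migration, and the mild amine base does not eliminate the β-acyloxy group.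

Step 11
Reactants: 18 (1E,3R,4R,5R,6R)-3-acetoxy-6-(6-ethyl-3,5-dimethyl-4-oxo-4H-pyran-2-yl)-1-iodo-2,4-dimethylhept-1-en-5-yl propanoate; 9 2-(1-chloroethyl)-3,5-dimethyl-6-[(2S,3S)-3-(triethylsilyloxy)pentan-2-yl]-4H-pyran-4-one (1.5 equiv)
Product: 20 (2R,3R,4R,5R,6E,8S)-5-acetoxy-2-(6-ethyl-3,5-dimethyl-4-oxo-4H-pyran-2-yl)-8-{6-[(2S,3S)-3-hydroxypentan-2-yl]-3,5-dimethyl-4-oxo-4H-pyran-2-yl}-4,6-dimethylnon-6-en-3-yl propanoate (target CNP0331774.1), via silyl ether 19 (not isolated)
Conditions: NiCl2(dme) (10 mol%), (3aR,3a'R,8aS,8a'S)-2,2'-(cyclopropane-1,1-diyl)bis(3a,8a-dihydro-8H-indeno[1,2-d]oxazole) (12 mol%), Mn powder (3 equiv), NaI (0.5 equiv), DMA, 0 °C, 12 h; then 1 M aq. HCl, THF, rt, 1 h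
Reagents that add atoms: none
Why: Ni-catalysed enantioconvergent reductive cross-electrophile coupling of a secondary heterobenzylic chloride with an alkenyl halide: zerovalent nickel inserts into the C–I bond with retention of the E geometry, the chloride (via the iodide) gives a planar pyrone-stabilised radical, and the chiral bis(oxazoline) nickel complex fixes (S) at C-g on radical capture and reductive elimination whichever epimer of 9 is used; the acidic quench then removes the triethylsilyl group and leaves both esters intact.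

**Compound list**

1 | 3-pentanone | CCC(=O)CC | starting material
2 | propionic acid | CCC(=O)O | starting material
3 | 2,6-diethyl-3,5-dimethyl-4H-pyran-4-one | CCc1oc(CC)c(C)c(=O)c1C | intermediate
4 | lithium (2Z)-6-ethyl-2-ethylidene-3,5-dimethyl-2H-pyran-4-olate | C/C=C1\OC(CC)=C(C)C([O-])=C1C.[Li+] | intermediate (not isolated)
5 | triethyl{[(2Z)-6-ethyl-2-ethylidene-3,5-dimethyl-2H-pyran-4-yl]oxy}silane | C/C=C1\OC(CC)=C(C)C(O[Si](CC)(CC)CC)=C1C | intermediate
6 | propanal | CCC=O | starting material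
7 | 2-ethyl-3,5-dimethyl-6-[(2S,3S)-3-(triethylsilyloxy)pentan-2-yl]-4H-pyran-4-one | CCc1oc([C@@H](C)[C@@H](O[Si](CC)(CC)CC)CC)c(C)c(=O)c1C | intermediate
8 | lithium (2Z)-2-ethylidene-3,5-dimethyl-6-[(2S,3S)-3-(triethylsilyloxy)pentan-2-yl]-2H-pyran-4-olate | C/C=C1\OC([C@@H](C)[C@@H](O[Si](CC)(CC)CC)CC)=C(C)C([O-])=C1C.[Li+] | intermediate (not isolated)
9 | 2-(1-chloroethyl)-3,5-dimethyl-6-[(2S,3S)-3-(triethylsilyloxy)pentan-2-yl]-4H-pyran-4-one (both CHCl epimers) | CC(Cl)c1oc([C@@H](C)[C@@H](O[Si](CC)(CC)CC)CC)c(C)c(=O)c1C | intermediate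
10 | (E)-3-iodo-2-methylprop-2-en-1-ol | OC/C(C)=C/I | starting material
11 | (E)-3-iodo-2-methylprop-2-enal | O=C/C(C)=C/I | intermediate
12 | (E)-crotylboronic acid pinacol ester | C/C=C/CB1OC(C)(C)C(C)(C)O1 | starting material
13 | (1E,3R,4R)-1-iodo-2,4-dimethylhexa-1,5-dien-3-ol | C=C[C@@H](C)[C@@H](O)/C(C)=C/I | intermediate
14 | (1E,3R,4R)-1-iodo-2,4-dimethylhexa-1,5-dien-3-yl acetate | C=C[C@@H](C)[C@@H](OC(C)=O)/C(C)=C/I | intermediate
15 | (1E,3R,4R)-5,6-dihydroxy-1-iodo-2,4-dimethylhex-1-en-3-yl acetate (both C5 epimers) | OCC(O)[C@@H](C)[C@@H](OC(C)=O)/C(C)=C/I | intermediate (not isolated)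
16 | (2S,3R,4E)-3-acetoxy-5-iodo-2,4-dimethylpent-4-enal | O=C[C@@H](C)[C@@H](OC(C)=O)/C(C)=C/I | intermediate
17 | (1E,3R,4R,5R,6R)-6-(6-ethyl-3,5-dimethyl-4-oxo-4H-pyran-2-yl)-5-hydroxy-1-iodo-2,4-dimethylhept-1-en-3-yl acetate | O[C@H]([C@@H](C)[C@@H](OC(C)=O)/C(C)=C/I)[C@@H](C)c1oc(CC)c(C)c(=O)c1C | intermediate
18 | (1E,3R,4R,5R,6R)-3-acetoxy-6-(6-ethyl-3,5-dimethyl-4-oxo-4H-pyran-2-yl)-1-iodo-2,4-dimethylhept-1-en-5-yl propanoate | CCC(=O)O[C@H]([C@@H](C)[C@@H](OC(C)=O)/C(C)=C/I)[C@@H](C)c1oc(CC)c(C)c(=O)c1C | intermediate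
19 | (2R,3R,4R,5R,6E,8S)-5-acetoxy-8-{3,5-dimethyl-4-oxo-6-[(2S,3S)-3-(triethylsilyloxy)pentan-2-yl]-4H-pyran-2-yl}-2-(6-ethyl-3,5-dimethyl-4-oxo-4H-pyran-2-yl)-4,6-dimethylnon-6-en-3-yl propanoate | CCC(=O)O[C@H]([C@@H](C)[C@@H](OC(C)=O)/C(C)=C/[C@H](C)c1oc([C@@H](C)[C@@H](O[Si](CC)(CC)CC)CC)c(C)c(=O)c1C)[C@@H](C)c1oc(CC)c(C)c(=O)c1C | intermediate (not isolated)
20 | (2R,3R,4R,5R,6E,8S)-5-acetoxy-2-(6-ethyl-3,5-dimethyl-4-oxo-4H-pyran-2-yl)-8-{6-[(2S,3S)-3-hydroxypentan-2-yl]-3,5-dimethyl-4-oxo-4H-pyran-2-yl}-4,6-dimethylnon-6-en-3-yl propanoate | CCC(=O)O[C@H]([C@@H](C)[C@@H](OC(C)=O)/C(C)=C/[C@H](C)c1oc([C@@H](C)[C@@H](O)CC)c(C)c(=O)c1C)[C@@H](C)c1oc(CC)c(C)c(=O)c1C | target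

**Step count**

Total: 11 steps. Longest linear sequence: 7 steps (steps 5–11, from 10).

**Three steps most likely to fail**

Step 3 (proposed new method). The Lewis-basic pyrone carbonyl of 7 and of traces of 3 can hold the silylium as a 4-silyloxypyrylium and slow turnover. The anti/syn ratio, the ee and the sense of induction are unproven; the antipodal IDPi would be used if the sense is reversed. The fallback uses known chemistry, sets out from 3 and comes back at 7. Pyrone 3 is deprotonated as in step 2 (lithium dienolate 4) and treated with propanal 6 at −78 °C, the established lateral aldol of 2-ethyl-4-pyrones. The racemic anti aldol 2-ethyl-6-(3-hydroxypentan-2-yl)-3,5-dimethyl-4H-pyran-4-one F1 is separated from its syn isomer and resolved with Amano lipase PS and vinyl acetate in MTBE. The fast-reacting enantiomer is converted into the (2R,3R)-acetate F3, and the remaining (2S,3S)-alcohol F2 is silylated with Et3SiOTf and 2,6-lutidine to give 7.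

Step 9 (second use of the new dienol-ether reactivity). The β-acetoxy aldehyde 16 can eliminate acetic acid, and the C-a/C-b simple diastereoselection rests on a transition-state argument only. The fallback uses known chemistry, sets out from 13 (with 3) and comes back at 18. Alcohol 13 is silylated (Et3SiOTf, 2,6-lutidine) to the triethylsilyl ether F4. F4 is cleaved with OsO4/NaIO4/2,6-lutidine, through the diol F5 (not isolated), to the base-stable β-silyloxy aldehyde F6. F6 is added at −78 °C to lithium dienolate 4, made from 3 as in step 2 (known lateral lithium aldol); the Felkin, anti aldol alcohol F7 is isolated by chromatography. Propionylation ((EtCO)2O, DMAP, pyridine) gives the propanoate F8, HF·pyridine frees the allylic hydroxy propanoate F9, and acetylation (Ac2O, DMAP, pyridine) gives 18.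

Step 11. A pyronyl-ethyl chloride and a trisubstituted alkenyl iodide are untested partners in this nickel coupling. The allylic acetate could undergo oxidative addition, 9 can homocouple or be reduced, and the ligand antipode would be needed if the sense at C-g is opposite. The fallback sets out from 9 and 18 and comes back at 19. Zinc insertion (Zn dust, LiCl, THF) converts 9 into the secondary organozinc chloride F10, which is coupled with 18 under Pd(OAc)2/SPhos in THF (Negishi coupling). This gives 19 as a pair of C-g epimers; 19 is then isolated, the (8S)-epimer separated by preparative HPLC and desilylated (1 M aq. HCl, THF) to 20.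

**Further compounds**

F1 | step 3 | rac-2-ethyl-6-[(2S*,3S*)-3-hydroxypentan-2-yl]-3,5-dimethyl-4H-pyran-4-one (racemate, one enantiomer drawn) | CCc1oc([C@@H](C)[C@@H](O)CC)c(C)c(=O)c1C
F2 | step 3 | 2-ethyl-6-[(2S,3S)-3-hydroxypentan-2-yl]-3,5-dimethyl-4H-pyran-4-one | CCc1oc([C@@H](C)[C@@H](O)CC)c(C)c(=O)c1C
F3 | step 3 | (2R,3R)-2-(6-ethyl-3,5-dimethyl-4-oxo-4H-pyran-2-yl)pentan-3-yl acetate | CCc1oc([C@H](C)[C@H](OC(C)=O)CC)c(C)c(=O)c1C
F4 | step 9 | triethyl{[(1E,3R,4R)-1-iodo-2,4-dimethylhexa-1,5-dien-3-yl]oxy}silane | C=C[C@@H](C)[C@@H](O[Si](CC)(CC)CC)/C(C)=C/I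
F5 | step 9 | (3R,4R,5E)-6-iodo-3,5-dimethyl-4-(triethylsilyloxy)hex-5-ene-1,2-diol (both C2 epimers) | OCC(O)[C@@H](C)[C@@H](O[Si](CC)(CC)CC)/C(C)=C/I
F6 | step 9 | (2S,3R,4E)-5-iodo-2,4-dimethyl-3-(triethylsilyloxy)pent-4-enal | O=C[C@@H](C)[C@@H](O[Si](CC)(CC)CC)/C(C)=C/I
F7 | step 9 | 2-ethyl-6-[(2R,3R,4R,5R,6E)-3-hydroxy-7-iodo-4,6-dimethyl-5-(triethylsilyloxy)hept-6-en-2-yl]-3,5-dimethyl-4H-pyran-4-one | O[C@H]([C@@H](C)[C@@H](O[Si](CC)(CC)CC)/C(C)=C/I)[C@@H](C)c1oc(CC)c(C)c(=O)c1C
F8 | step 9 | (1E,3R,4R,5R,6R)-6-(6-ethyl-3,5-dimethyl-4-oxo-4H-pyran-2-yl)-1-iodo-2,4-dimethyl-3-(triethylsilyloxy)hept-1-en-5-yl propanoate | CCC(=O)O[C@H]([C@@H](C)[C@@H](O[Si](CC)(CC)CC)/C(C)=C/I)[C@@H](C)c1oc(CC)c(C)c(=O)c1C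
F9 | step 9 | (1E,3R,4S,5R,6R)-6-(6-ethyl-3,5-dimethyl-4-oxo-4H-pyran-2-yl)-3-hydroxy-1-iodo-2,4-dimethylhept-1-en-5-yl propanoate | CCC(=O)O[C@H]([C@@H](C)[C@@H](O)/C(C)=C/I)[C@@H](C)c1oc(CC)c(C)c(=O)c1C
F10 | step 11 | chloro{1-[3,5-dimethyl-4-oxo-6-((2S,3S)-3-(triethylsilyloxy)pentan-2-yl)-4H-pyran-2-yl]ethyl}zinc (both epimers) | CC([Zn]Cl)c1oc([C@@H](C)[C@@H](O[Si](CC)(CC)CC)CC)c(C)c(=O)c1C
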